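**Plan**

- Numbering: isoflavan with chroman rings A and C (O1, C2, C3, C4, C5–C8), aryl ring B (C1'–C6') and ring D, the dimethylpyran fused at C4'–C5'.
- Retrosynthesis: after removal of the C7 silyl ether, one operation cuts C3'–CH2 (prenyl), C5'–CH= and O4'–CMe2 (ring D). Ring B allows this because it has oxygen at C2' and C4', carbon groups at C3' and C5', and a blocked C1', so both carbon groups can come from the ring B oxygens by [3,3] shifts of a 2'-O-(1,1-dimethylallyl) 4'-O-(1,1-dimethylpropargyl) bis-ether.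
- The bis-ether goes back by O–C cuts to an isoflavan whose O4' (benzyl) and O2' (methoxymethyl) are told apart from the start; ring C is cut at O1–C2 (Mitsunobu) and C3–C4 at an auxiliary-controlled enolate benzylation.
- Forward: the ring A benzyl bromide and the ring B arylacetyl imide are joined at C3–C4, ring C is closed, O4' and then O2' are etherified, and ring D and the prenyl group arise together in the key step.
- Stereochemistry: the only stereocentre, C3 (R), is set by the (R)-4-benzyloxazolidinone in the alkylation and is not touched afterwards.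

Key step: step 16

Assumption: 1-[4-(benzyloxy)-2-hydroxyphenyl]ethanone and 3-chloro-3-methylbut-1-yne are taken as catalogue compounds; the former is otherwise one benzylation (BnBr, K2CO3) from 2,4-dihydroxyacetophenone.

**Route**

Step 1
Reactants: 1 2,4-dihydroxybenzaldehyde
Product: 2 2-hydroxy-4-(triisopropylsilyloxy)benzaldehyde
Conditions: i-Pr3SiCl, imidazole, CH2Cl2, 0 °C to rt
Reagents that add atoms: chlorotriisopropylsilane, CC(C)[Si](Cl)(C(C)C)C(C)C
Why: Selective O-silylation, because the C2 hydroxyl is hydrogen-bonded to the aldehyde and hindered, so the bulky silyl chloride should take only the C4 hydroxyl.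

Step 2
Reactants: 2 2-hydroxy-4-(triisopropylsilyloxy)benzaldehyde
Product: 3 2-(benzyloxy)-4-(triisopropylsilyloxy)benzaldehyde
Conditions: BnBr, K2CO3, acetone, 50 °C
Reagents that add atoms: benzyl bromide, BrCc1ccccc1
Why: Williamson etherification of the remaining phenol; the triisopropylsilyl ether is chosen because it should tolerate carbonate where a smaller silyl ether para to the formyl group might be lost.

Step 3
Reactants: 3 2-(benzyloxy)-4-(triisopropylsilyloxy)benzaldehyde
Product: 4 [2-(benzyloxy)-4-(triisopropylsilyloxy)phenyl]methanol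
Conditions: NaBH4, MeOH/THF, 0 °C
Reagents that add atoms: none
Why: Borohydride reduction of an aryl aldehyde to the benzyl alcohol, with both ethers inert.

Step 4
Reactants: 4 [2-(benzyloxy)-4-(triisopropylsilyloxy)phenyl]methanol
Product: 5 2-(benzyloxy)-4-(triisopropylsilyloxy)benzyl bromide
Conditions: CBr4, PPh3, CH2Cl2, 0 °C; used at once
Reagents that add atoms: carbon tetrabromide, BrC(Br)(Br)Br
Why: Appel reaction under neutral conditions, which suits an electron-rich benzyl bromide that would not survive acid or storage.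

Step 5
Reactants: 6 1-[4-(benzyloxy)-2-hydroxyphenyl]ethanone
Product: 7 1-[4-(benzyloxy)-2-(methoxymethoxy)phenyl]ethanone
Conditions: MeOCH2Cl, i-Pr2NEt, CH2Cl2, 0 °C to reflux
Reagents that add atoms: chloromethyl methyl ether, COCCl
Why: Acetal protection of the chelated phenol, giving a ring B whose O2' (methoxymethyl, stable to base, hydride and hydrogenolysis) and O4' (benzyl) can later be freed separately.

Step 6
Reactants: 7 1-[4-(benzyloxy)-2-(methoxymethoxy)phenyl]ethanone
Product: 9 [4-(benzyloxy)-2-(methoxymethoxy)phenyl]acetic acid, via thiomorpholide 8 (not isolated)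
Conditions: S8, morpholine, 130 °C; then NaOH, EtOH/H2O, reflux; 1 M HCl to pH 4 at 0 °C
Reagents that add atoms: sulfur, S1SSSSSSS1 (found in 8 only); morpholine, C1COCCN1 (found in 8 only); sodium hydroxide, [Na+].[OH-] (supplies both oxygen atoms of the acid)
Why: Willgerodt–Kindler reaction moves the oxidised carbon to the chain terminus as a thioamide, and basic hydrolysis gives the arylacetic acid while the benzyl and methoxymethyl ethers are base-stable.

Step 7
Reactants: 9 [4-(benzyloxy)-2-(methoxymethoxy)phenyl]acetic acid; 10 (R)-4-benzyl-1,3-oxazolidin-2-one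
Product: 12 (4R)-4-benzyl-3-{[4-(benzyloxy)-2-(methoxymethoxy)phenyl]acetyl}-1,3-oxazolidin-2-one, via mixed pivalic anhydride 11 (not isolated)
Conditions: t-BuCOCl, Et3N, THF, −20 °C; then 10, LiCl, −20 °C to rt
Reagents that add atoms: pivaloyl chloride, CC(C)(C)C(Cl)=O (acyl group found in 11 only)
Why: Mixed-anhydride N-acylation of the oxazolidinone, in which the nucleophile attacks the less hindered arylacetyl carbonyl of 11.

Step 8
Reactants: 12 (4R)-4-benzyl-3-{[4-(benzyloxy)-2-(methoxymethoxy)phenyl]acetyl}-1,3-oxazolidin-2-one; 5 2-(benzyloxy)-4-(triisopropylsilyloxy)benzyl bromide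
Product: 14 (4R)-4-benzyl-3-{(2R)-3-[2-(benzyloxy)-4-(triisopropylsilyloxy)phenyl]-2-[4-(benzyloxy)-2-(methoxymethoxy)phenyl]propanoyl}-1,3-oxazolidin-2-one, via sodium enolate 13 (not isolated)
Conditions: NaN(SiMe3)2, THF, −78 °C; then 5, −78 to −40 °C
Reagents that add atoms: sodium bis(trimethylsilyl)amide, C[Si](C)(C)[N-][Si](C)(C)C.[Na+] (sodium found in 13 only)
Why: Evans alkylation, in which the chelated Z-enolate is shielded on one face by the C4 benzyl group of the auxiliary and the bromide enters from the other face; with the (R)-auxiliary this should give the (2R) centre (aryl ranks above the new CH2), which becomes C3 (R) of the isoflavan.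

Step 9
Reactants: 14 (4R)-4-benzyl-3-{(2R)-3-[2-(benzyloxy)-4-(triisopropylsilyloxy)phenyl]-2-[4-(benzyloxy)-2-(methoxymethoxy)phenyl]propanoyl}-1,3-oxazolidin-2-one
Product: 15 (2R)-3-[2-(benzyloxy)-4-(triisopropylsilyloxy)phenyl]-2-[4-(benzyloxy)-2-(methoxymethoxy)phenyl]propan-1-ol
Conditions: LiBH4, MeOH (1 equiv), THF, 0 °C
Reagents that add atoms: none
Why: Reductive cleavage of the imide at the exocyclic carbonyl by a non-basic hydride, so the α-aryl centre should not epimerise and the auxiliary is recovered.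

Step 10
Reactants: 15 (2R)-3-[2-(benzyloxy)-4-(triisopropylsilyloxy)phenyl]-2-[4-(benzyloxy)-2-(methoxymethoxy)phenyl]propan-1-ol
Product: 16 (2R)-3-[2-hydroxy-4-(triisopropylsilyloxy)phenyl]-2-[4-hydroxy-2-(methoxymethoxy)phenyl]propan-1-ol
Conditions: H2 (1 atm), Pd/C, EtOAc, rt
Reagents that add atoms: none
Why: Hydrogenolysis removes both benzyl ethers in one operation and leaves the silyl ether, the acetal and the primary alcohol.

Step 11
Reactants: 16 (2R)-3-[2-hydroxy-4-(triisopropylsilyloxy)phenyl]-2-[4-hydroxy-2-(methoxymethoxy)phenyl]propan-1-ol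
Product: 17 (3R)-4'-hydroxy-2'-(methoxymethoxy)-7-(triisopropylsilyloxy)isoflavan
Conditions: PPh3, DIAD, THF (0.01 M), 0 °C to rt
Reagents that add atoms: none
Why: Intramolecular Mitsunobu etherification closes ring C by 6-exo-tet attack of the ring A phenol on the activated primary CH2 (not the stereocentre); the 4'-phenol cannot reach this carbon within the molecule, O2' is capped so closure to a dihydrobenzofuran is excluded, and high dilution disfavours intermolecular etherification.

Step 12
Reactants: 17 (3R)-4'-hydroxy-2'-(methoxymethoxy)-7-(triisopropylsilyloxy)isoflavan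
Product: 18 (3R)-2'-(methoxymethoxy)-4'-(2-methylbut-3-yn-2-yloxy)-7-(triisopropylsilyloxy)isoflavan
Conditions: 3-chloro-3-methylbut-1-yne, DBU, CuCl2·2H2O (cat.), MeCN, 0 °C, Ar
Reagents that add atoms: 3-chloro-3-methylbut-1-yne, CC(C)(Cl)C#C
Why: Copper-catalysed propargylic substitution through a copper acetylide gives the tertiary aryl propargyl ether at the only free phenol, under conditions mild enough for the silyl ether.

Step 13
Reactants: 18 (3R)-2'-(methoxymethoxy)-4'-(2-methylbut-3-yn-2-yloxy)-7-(triisopropylsilyloxy)isoflavan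
Product: 20 (3R)-2'-hydroxy-4'-(2-methylbut-3-yn-2-yloxy)-7-(triisopropylsilyloxy)isoflavan, via trimethylsilyl ether 19 (not isolated)
Conditions: Me3SiOTf, 2,2'-bipyridyl, MeCN, 0 °C to rt; then H2O; NaHCO3 wash
Reagents that add atoms: trimethylsilyl trifluoromethanesulfonate, C[Si](C)(C)OS(=O)(=O)C(F)(F)F (silyl group found in 19 only)
Why: The bipyridyl-buffered silyl triflate is known to convert aromatic methoxymethyl ethers chemoselectively into aryl silyl ethers that hydrolyse on adding water; it should activate only the acetal and spare the tertiary propargyl ether, the alkyne and the aryl silyl ether.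

Step 14
Reactants: 21 2-methylbut-3-en-2-ol
Product: 23 methyl 2-methylbut-3-en-2-yl carbonate, via lithium alkoxide 22 (not isolated)
Conditions: n-BuLi, THF, −78 °C; then ClCO2Me, −78 °C to rt
Reagents that add atoms: methyl chloroformate, COC(Cl)=O; n-butyllithium, [Li]CCCC (lithium found in 22 only)
Why: O-acylation of the lithium alkoxide is the standard way to make a carbonate from a tertiary allylic alcohol.

Step 15
Reactants: 20 (3R)-2'-hydroxy-4'-(2-methylbut-3-yn-2-yloxy)-7-(triisopropylsilyloxy)isoflavan; 23 methyl 2-methylbut-3-en-2-yl carbonate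
Product: 24 (3R)-2'-(2-methylbut-3-en-2-yloxy)-4'-(2-methylbut-3-yn-2-yloxy)-7-(triisopropylsilyloxy)isoflavan
Conditions: Pd(PPh3)4 (5 mol %), THF, 0 °C, short reaction time
Reagents that add atoms: none
Why: Tsuji–Trost O-allylation, in which zerovalent palladium ionises the carbonate with loss of CO2, the methoxide deprotonates the phenol, and the phenoxide attacks the 1,1-dimethylallyl palladium cation at its more substituted end under kinetic control at low temperature to give the tertiary ether.

Step 16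
Reactants: 24 (3R)-2'-(2-methylbut-3-en-2-yloxy)-4'-(2-methylbut-3-yn-2-yloxy)-7-(triisopropylsilyloxy)isoflavan
Product: 28 2,2-dimethyl-8-(3-methylbut-2-en-1-yl)-6-[(3R)-7-(triisopropylsilyloxy)chroman-3-yl]-2H-chromen-7-ol (7-O-triisopropylsilyl ether of the target), via prenyl phenol 25 (not isolated), via allenyl phenol 26 (not isolated), via quinone methide 27 (not isolated)
Conditions: PhNEt2 (degassed), 115 °C; then 195 °C, Ar
Reagents that add atoms: none
Why: At 115 °C the 2'-O-(1,1-dimethylallyl) ether undergoes an aromatic Claisen rearrangement through a chair [3,3] transition state to C3' and the dienone enolises to prenyl phenol 25 (C3'–CH2 bond, allyl termini inverted); at 195 °C the 4'-O-propargyl ether makes the second [3,3] shift to C5', enolisation gives allenyl phenol 26, a 1,5-hydrogen shift gives ortho-quinone methide 27, and this closes to the chromene. The closest known reactions are the thermal Claisen rearrangement of aryl 1,1-dimethylallyl ethers to ortho-prenylphenols and the thermal conversion of aryl 1,1-dimethylpropargyl ethers into 2,2-dimethyl-2H-chromenes, run here one after the other in one flask. Ring D closes by a thermal disrotatory oxa-6π electrocyclisation of the 1-oxatriene O=C4'–C5'=CH–CH=CMe2 of 27, which forms the O4'–CMe2 bond. No stereocentre is formed, and C3, which bears no acidic hydrogen, is a spectator. The regiochemistry needed is built into ring B: C1' carries the chroman, so O2' can deliver its allyl group productively only to C3' (a shift to C1' gives a dienone that cannot enolise and reverts), and with C3' filled O4' can deliver only to C5'. The order needed (allyl before propargyl) follows from the lower barrier of the tertiary allyl ether and is held by the temperature plateau, while the amine solvent suppresses acid-catalysed loss of isoprene and cyclisation of the prenyl phenol.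

Step 17
Reactants: 28 2,2-dimethyl-8-(3-methylbut-2-en-1-yl)-6-[(3R)-7-(triisopropylsilyloxy)chroman-3-yl]-2H-chromen-7-ol (7-O-triisopropylsilyl ether of the target)
Product: 29 (3R)-3-[7-hydroxy-2,2-dimethyl-8-(3-methylbut-2-en-1-yl)-2H-chromen-6-yl]chroman-7-ol (CNP0331403.1)
Conditions: Bu4NF, AcOH, THF, 0 °C
Reagents that add atoms: none
Why: Fluoride cleavage of the aryl silyl ether, buffered with acetic acid so that the electron-rich phenoxide, the chromene and the prenyl group are not exposed to strong base.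

**Compound list**

1 | 2,4-dihydroxybenzaldehyde | O=Cc1ccc(O)cc1O | starting material
2 | 2-hydroxy-4-(triisopropylsilyloxy)benzaldehyde | O=Cc1ccc(O[Si](C(C)C)(C(C)C)C(C)C)cc1O | intermediate
3 | 2-(benzyloxy)-4-(triisopropylsilyloxy)benzaldehyde | O=Cc1ccc(O[Si](C(C)C)(C(C)C)C(C)C)cc1OCc1ccccc1 | intermediate
4 | [2-(benzyloxy)-4-(triisopropylsilyloxy)phenyl]methanol | OCc1ccc(O[Si](C(C)C)(C(C)C)C(C)C)cc1OCc1ccccc1 | intermediate
5 | 2-(benzyloxy)-4-(triisopropylsilyloxy)benzyl bromide | BrCc1ccc(O[Si](C(C)C)(C(C)C)C(C)C)cc1OCc1ccccc1 | intermediate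
6 | 1-[4-(benzyloxy)-2-hydroxyphenyl]ethanone | CC(=O)c1ccc(OCc2ccccc2)cc1O | starting material
7 | 1-[4-(benzyloxy)-2-(methoxymethoxy)phenyl]ethanone | CC(=O)c1ccc(OCc2ccccc2)cc1OCOC | intermediate
8 | 2-[4-(benzyloxy)-2-(methoxymethoxy)phenyl]-1-(morpholin-4-yl)ethanethione (not isolated) | S=C(Cc1ccc(OCc2ccccc2)cc1OCOC)N1CCOCC1 | intermediate
9 | [4-(benzyloxy)-2-(methoxymethoxy)phenyl]acetic acid | OC(=O)Cc1ccc(OCc2ccccc2)cc1OCOC | intermediate
10 | (R)-4-benzyl-1,3-oxazolidin-2-one | O=C1N[C@H](Cc2ccccc2)CO1 | starting material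
11 | [4-(benzyloxy)-2-(methoxymethoxy)phenyl]acetic pivalic anhydride (not isolated) | CC(C)(C)C(=O)OC(=O)Cc1ccc(OCc2ccccc2)cc1OCOC | intermediate
12 | (4R)-4-benzyl-3-{[4-(benzyloxy)-2-(methoxymethoxy)phenyl]acetyl}-1,3-oxazolidin-2-one | O=C(Cc1ccc(OCc2ccccc2)cc1OCOC)N1[C@H](Cc2ccccc2)COC1=O | intermediate
13 | sodium (Z)-enolate of 12 (not isolated) | [Na+].[O-]/C(=C\c1ccc(OCc2ccccc2)cc1OCOC)N1[C@H](Cc2ccccc2)COC1=O | intermediate
14 | (4R)-4-benzyl-3-{(2R)-3-[2-(benzyloxy)-4-(triisopropylsilyloxy)phenyl]-2-[4-(benzyloxy)-2-(methoxymethoxy)phenyl]propanoyl}-1,3-oxazolidin-2-one | O=C([C@H](Cc1ccc(O[Si](C(C)C)(C(C)C)C(C)C)cc1OCc1ccccc1)c1ccc(OCc2ccccc2)cc1OCOC)N1[C@H](Cc2ccccc2)COC1=O | intermediate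
15 | (2R)-3-[2-(benzyloxy)-4-(triisopropylsilyloxy)phenyl]-2-[4-(benzyloxy)-2-(methoxymethoxy)phenyl]propan-1-ol | OC[C@H](Cc1ccc(O[Si](C(C)C)(C(C)C)C(C)C)cc1OCc1ccccc1)c1ccc(OCc2ccccc2)cc1OCOC | intermediate
16 | (2R)-3-[2-hydroxy-4-(triisopropylsilyloxy)phenyl]-2-[4-hydroxy-2-(methoxymethoxy)phenyl]propan-1-ol | OC[C@H](Cc1ccc(O[Si](C(C)C)(C(C)C)C(C)C)cc1O)c1ccc(O)cc1OCOC | intermediate
17 | (3R)-4'-hydroxy-2'-(methoxymethoxy)-7-(triisopropylsilyloxy)isoflavan | COCOc1cc(O)ccc1[C@@H]1COc2cc(O[Si](C(C)C)(C(C)C)C(C)C)ccc2C1 | intermediate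
18 | (3R)-2'-(methoxymethoxy)-4'-(2-methylbut-3-yn-2-yloxy)-7-(triisopropylsilyloxy)isoflavan | C#CC(C)(C)Oc1ccc([C@@H]2COc3cc(O[Si](C(C)C)(C(C)C)C(C)C)ccc3C2)c(OCOC)c1 | intermediate
19 | (3R)-4'-(2-methylbut-3-yn-2-yloxy)-7-(triisopropylsilyloxy)-2'-(trimethylsilyloxy)isoflavan (not isolated) | C#CC(C)(C)Oc1ccc([C@@H]2COc3cc(O[Si](C(C)C)(C(C)C)C(C)C)ccc3C2)c(O[Si](C)(C)C)c1 | intermediate
20 | (3R)-2'-hydroxy-4'-(2-methylbut-3-yn-2-yloxy)-7-(triisopropylsilyloxy)isoflavan | C#CC(C)(C)Oc1ccc([C@@H]2COc3cc(O[Si](C(C)C)(C(C)C)C(C)C)ccc3C2)c(O)c1 | intermediate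
21 | 2-methylbut-3-en-2-ol | CC(C)(O)C=C | starting material
22 | lithium 2-methylbut-3-en-2-olate (not isolated) | [Li+].[O-]C(C)(C)C=C | intermediate
23 | methyl 2-methylbut-3-en-2-yl carbonate | COC(=O)OC(C)(C)C=C | intermediate
24 | (3R)-2'-(2-methylbut-3-en-2-yloxy)-4'-(2-methylbut-3-yn-2-yloxy)-7-(triisopropylsilyloxy)isoflavan | C#CC(C)(C)Oc1ccc([C@@H]2COc3cc(O[Si](C(C)C)(C(C)C)C(C)C)ccc3C2)c(OC(C)(C)C=C)c1 | intermediate
25 | (3R)-2'-hydroxy-3'-(3-methylbut-2-en-1-yl)-4'-(2-methylbut-3-yn-2-yloxy)-7-(triisopropylsilyloxy)isoflavan (not isolated) | C#CC(C)(C)Oc1ccc([C@@H]2COc3cc(O[Si](C(C)C)(C(C)C)C(C)C)ccc3C2)c(O)c1CC=C(C)C | intermediate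
26 | (3R)-2',4'-dihydroxy-3'-(3-methylbut-2-en-1-yl)-5'-(3-methylbuta-1,2-dien-1-yl)-7-(triisopropylsilyloxy)isoflavan (not isolated) | CC(C)=C=Cc1cc([C@@H]2COc3cc(O[Si](C(C)C)(C(C)C)C(C)C)ccc3C2)c(O)c(CC=C(C)C)c1O | intermediate
27 | 3-hydroxy-2-(3-methylbut-2-en-1-yl)-6-[(Z)-3-methylbut-2-en-1-ylidene]-4-[(3R)-7-(triisopropylsilyloxy)chroman-3-yl]cyclohexa-2,4-dien-1-one (not isolated) | CC(C)=C/C=C1/C=C([C@@H]2COc3cc(O[Si](C(C)C)(C(C)C)C(C)C)ccc3C2)C(O)=C(CC=C(C)C)C1=O | intermediate
28 | 2,2-dimethyl-8-(3-methylbut-2-en-1-yl)-6-[(3R)-7-(triisopropylsilyloxy)chroman-3-yl]-2H-chromen-7-ol (7-O-triisopropylsilyl ether of the target) | CC(C)=CCc1c(O)c([C@@H]2COc3cc(O[Si](C(C)C)(C(C)C)C(C)C)ccc3C2)cc2c1OC(C)(C)C=C2 | intermediate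
29 | (3R)-3-[7-hydroxy-2,2-dimethyl-8-(3-methylbut-2-en-1-yl)-2H-chromen-6-yl]chroman-7-ol | CC(C)=CCc1c(O)c([C@@H]2COc3cc(O)ccc3C2)cc2c1OC(C)(C)C=C2 | target

**Count and risks**

Total step count: 17. Longest linear sequence: 13 steps (from 1 to 29 through steps 1–4, 8–13 and 15–17). The arylacetyl branch from 6 (steps 5–7) joins at step 8 and runs 12 steps to 29; carbonate 23 (step 14) joins at step 15.

Steps most likely to fail:

1. Step 16. The two shifts may not keep their order (the propargyl ether may begin to move towards C3' before the allyl group has arrived there), and the free, electron-rich phenol formed in the first shift may degrade at the temperature of the second. Fallback: setting out from 24, the bis-ether would be heated only to 110 °C in toluene so that the allyl shift alone occurs, and prenyl phenol 25 would be isolated. Its 2'-hydroxyl would be acetylated (Ac2O, pyridine) to (3R)-2'-acetoxy-3'-(3-methylbut-2-en-1-yl)-4'-(2-methylbut-3-yn-2-yloxy)-7-(triisopropylsilyloxy)isoflavan F1. Heating F1 in PhNEt2 at 195 °C should give the 2'-O-acetate of 28 F2. Hydrazine hydrate in THF/MeOH at 0 °C would remove the aryl acetate and leave the silyl ether, returning to the route at 28.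

2. Step 15. The phenoxide may attack the primary end of the allyl palladium cation, the tertiary ether may be re-ionised by palladium and drift to the linear prenyl ether, or the hindered 2'-phenoxide may react too slowly. Fallback: setting out from 17, the 4'-hydroxyl would be pivaloylated (t-BuCOCl, Et3N, DMAP) to (3R)-2'-(methoxymethoxy)-4'-(pivaloyloxy)-7-(triisopropylsilyloxy)isoflavan F3. HCl in MeOH at 40 °C would free O2' to give (3R)-2'-hydroxy-4'-(pivaloyloxy)-7-(triisopropylsilyloxy)isoflavan F4. Copper-catalysed propargylation as in step 12 would give (3R)-2'-(2-methylbut-3-yn-2-yloxy)-4'-(pivaloyloxy)-7-(triisopropylsilyloxy)isoflavan F5. Semi-hydrogenation over Pd/CaCO3 poisoned with Pb(OAc)2 and quinoline would give the tertiary allyl ether (3R)-2'-(2-methylbut-3-en-2-yloxy)-4'-(pivaloyloxy)-7-(triisopropylsilyloxy)isoflavan F6, with no regiochemical question. i-Bu2AlH at −78 °C would remove the pivalate to give (3R)-4'-hydroxy-2'-(2-methylbut-3-en-2-yloxy)-7-(triisopropylsilyloxy)isoflavan F7, and propargylation of F7 as in step 12 would return to the route at 24.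

3. Step 13. The Lewis-acidic acetal cleavage may ionise the tertiary propargylic ether or remove the silyl ether. Fallback: setting out from 17, the acetal would be cleaved before any propargyl ether is present (HCl, MeOH, 40 °C) to give (3R)-2',4'-dihydroxy-7-(triisopropylsilyloxy)isoflavan F8. Copper-catalysed propargylation with one equivalent of 3-chloro-3-methylbut-1-yne at −10 °C is then expected to take the unhindered 4'-hydroxyl in preference to the 2'-hydroxyl, which is flanked by the chroman C3, returning to the route at 20 after chromatography.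

**Further compounds**

F1 | step 16 | (3R)-2'-acetoxy-3'-(3-methylbut-2-en-1-yl)-4'-(2-methylbut-3-yn-2-yloxy)-7-(triisopropylsilyloxy)isoflavan | C#CC(C)(C)Oc1ccc([C@@H]2COc3cc(O[Si](C(C)C)(C(C)C)C(C)C)ccc3C2)c(OC(C)=O)c1CC=C(C)C
F2 | step 16 | 2'-O-acetate of 28 | CC(C)=CCc1c(OC(C)=O)c([C@@H]2COc3cc(O[Si](C(C)C)(C(C)C)C(C)C)ccc3C2)cc2c1OC(C)(C)C=C2
F3 | step 15 | (3R)-2'-(methoxymethoxy)-4'-(pivaloyloxy)-7-(triisopropylsilyloxy)isoflavan | COCOc1cc(OC(=O)C(C)(C)C)ccc1[C@@H]1COc2cc(O[Si](C(C)C)(C(C)C)C(C)C)ccc2C1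
F4 | step 15 | (3R)-2'-hydroxy-4'-(pivaloyloxy)-7-(triisopropylsilyloxy)isoflavan | Oc1cc(OC(=O)C(C)(C)C)ccc1[C@@H]1COc2cc(O[Si](C(C)C)(C(C)C)C(C)C)ccc2C1
F5 | step 15 | (3R)-2'-(2-methylbut-3-yn-2-yloxy)-4'-(pivaloyloxy)-7-(triisopropylsilyloxy)isoflavan | C#CC(C)(C)Oc1cc(OC(=O)C(C)(C)C)ccc1[C@@H]1COc2cc(O[Si](C(C)C)(C(C)C)C(C)C)ccc2C1
F6 | step 15 | (3R)-2'-(2-methylbut-3-en-2-yloxy)-4'-(pivaloyloxy)-7-(triisopropylsilyloxy)isoflavan | C=CC(C)(C)Oc1cc(OC(=O)C(C)(C)C)ccc1[C@@H]1COc2cc(O[Si](C(C)C)(C(C)C)C(C)C)ccc2C1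
F7 | step 15 | (3R)-4'-hydroxy-2'-(2-methylbut-3-en-2-yloxy)-7-(triisopropylsilyloxy)isoflavan | C=CC(C)(C)Oc1cc(O)ccc1[C@@H]1COc2cc(O[Si](C(C)C)(C(C)C)C(C)C)ccc2C1
F8 | step 13 | (3R)-2',4'-dihydroxy-7-(triisopropylsilyloxy)isoflavan | Oc1ccc([C@@H]2COc3cc(O[Si](C(C)C)(C(C)C)C(C)C)ccc3C2)c(O)c1
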